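**Unit first.** The natural-log unit of substrate is the one to reckon this flask in: at steady c_partner the loss of substrate is pseudo-first-order, so a given stretch of catalyst work takes off the same number of log units however much substrate stands. Alpha's substrate readings of 55% and 56% give 0.589 for the reach of a catalyst charge, the log of c_substrate charged over c_substrate left once the readings stop falling.

common to all: substrate 0.013 M; free catalyst 13 µM
- alpha: solid reagent 0.039 M; the very flask that is asked about, followed so far
- flask: solid reagent 0.0390 M; time 12 min

alpha run (percent of the substrate charged)

| time / min | target / % | substrate / % |
|---|---|---|
| 2.50 | 29 | 72 |
| 5.00 | 38 | 62 |
| 8.00 | 47 | 55 |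
| 10.0 | 44 | 56 |

(scatter of a reading: 1.5 percentage points)

- spring: at 12 min take out 90% of the target then present, then wait 12 min
- noon: change nothing and wait 12 min more
- summer: at 12 min add free catalyst, 100% of the amount charged, then wait 12 min
- dusk: at 12 min add substrate, 50.0% of the amount charged, then wait 12 min

- solid, in amounts per volume of the solution: solid reagent
- removed target is counted in
- the numbers in the tables scatter by 1.5 percentage points (one standard deviation)
- steps thought possible: substrate + partner + free catalyst -> free catalyst + target; solid reagent <-> partner; free catalyst -> spent catalyst
- at the start none of the solid reagent is in solution
- additions bring no volume worth counting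

* target, in percent of the substrate first charged, at 12 min
* the option that brings most further target ("none" if no option brings more than 2 percentage points) (spring / noon / summer / dusk / none)
* target present, with what was taken out counted in, in percent of the substrate first charged, after noon
* target present, with what was taken out counted in, in percent of the substrate first charged, after dusk

**Your hunch.** A shortage of solid reagent doesn't fit alpha. The target read at 8.00 min stands for 15.7% of the solid reagent charged, and the charge is larger than the substrate's, yet the readings have stalled. I read the stall as the catalyst dying.

**My number.** For this flask that reach gives 44.5% target at 12 min. Spring, noon and dusk bring no fresh catalyst, so I expect each to stay under 2 percentage points. Summer brings a second reach on the substrate left, worth 25 points.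

**The forecast.** It gives 45.5% now, 46% after noon and 46.7% after dusk, and picks summer, with a gain of about 24 points, a little below mine. Its ground: “That points to the catalyst dying, not to a shortage of partner.”

**The result.** The flask gives 46.0% at 12 min, 46.8% after noon and 47.5% after dusk. The best option is summer, with 26 points against the 25 points of a second reach, while dusk brings 1.6 points.

    substrate + partner + free catalyst → free catalyst + target (k = 66000 L² mol⁻² s⁻¹)
    solid reagent ⇌ partner, rate k2*(cs2 - [partner]) while solid is left; crystals form when [partner] > cs2 (solubility = 4.00 mM, k = 0.210 s⁻¹)
    free catalyst → spent catalyst (k = 0.00520 s⁻¹)

**Catalyst first.** At 0.596 min in the flask, free catalyst has a half-life of 2.2 min by its own decay, shorter than the 4.2 min of substrate by the step to target, and at 12.0 min the flask holds 2.37% of its catalyst free with 54% of its substrate left. In the flask, half of the dissolution up to 12 min is done by 0.596 min, sooner than that catalyst half-life, and partner stands at 0.00388 M at 1.20 min and 0.00400 M at 12.0 min. Scaled by charge, the reach comes to 1.45 for a neighbour flask charged with 3.2 × 10⁻⁵ M of free catalyst, which means 76.5% target, and at 12 min that neighbour stands at 77.4%.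

(The runs are simulated with made-up constants; scatter was added.)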